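**Retrosynthetic overview**
1. The last step is acid removal of six MOM ethers and one TBS ether. The C4–H bond comes from stereoretentive protodeboronation of a C4 tertiary boronic ester.
2. Key disconnection: the C4–aryl (ring D) bond. It is made together with C3–O by a dioxirane-triggered 1,2-aryl shift from boron to C4, in the ate complex of a (2S)-chromen-4-ylboronate and a 2-lithiostilbene.
3. Chromenylboronate ⇐ enol triflate ⇐ (2S)-flavanone (kinetic resolution) ⇐ chalcone ⇐ resorcinol + p-coumaric acid ⇐ 4-iodophenol + acrylic acid.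
4. Lithiostilbene ⇐ 2-bromostilbene ⇐ Heck coupling of 3,5-bis(MOMO)styrene (from resorcinol, C–H borylation, vinyl bromide) with 4-bromo-1,2-bis(MOMO)benzene (from catechol).
5. Ring order: rings A, B, D and E are bought as phenols. Ring C (pyran) closes first by oxa-Michael addition in step 2. A transient oxirane on C3–C4 is built and opened in the key step.

Structure read from the SMILES: (2R,3S,4S), that is 2,3-trans-3,4-trans (2-aryl α, 3-OH β, 4-aryl α). Flavan numbering is used throughout. MOM = CH2OCH3, pin = pinacolato, DMDO = dimethyldioxirane, dtbpy = 4,4'-di-tert-butyl-2,2'-bipyridine.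

Step 1
Reactants: 1 4-iodophenol; 2 acrylic acid
Product: 3 (E)-4-hydroxycinnamic acid
Conditions: Pd(OAc)2 (1 mol %), P(o-tol)3 (2 mol %), Et3N, MeCN, 80 °C; aq HCl work-up
Reagents that add atoms: none
Why: Mizoroki–Heck reaction in which oxidative addition of the aryl iodide to zerovalent palladium, syn insertion of acrylic acid and syn β-hydride elimination give only the E-cinnamic acid, the free phenol and acid being tolerated as ammonium salts.

Step 2
Reactants: 3 (E)-4-hydroxycinnamic acid; 4 resorcinol
Product: 6 (±)-liquiritigenin (7,4'-dihydroxyflavanone), via isoliquiritigenin 5 (not isolated)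
Conditions: BF3·OEt2 (solvent), 85 °C; crude, then NaOAc, EtOH/H2O, reflux
Reagents that add atoms: none
Why: Nencki-type Friedel–Crafts acylation in which the BF3-activated acid acylates resorcinol at C4 (para to one OH, ortho to the other), after which acetate catalyses the 6-endo oxa-Michael closure of the 2'-hydroxychalcone to ring C, leaving C2 racemic at this stage.

Step 3
Reactants: 6 (±)-liquiritigenin
Product: 7 (±)-7,4'-bis-O-MOM-liquiritigenin
Conditions: MOMCl (2.4 equiv), i-Pr2NEt, CH2Cl2, 0 °C to rt
Reagents that add atoms: chloromethyl methyl ether, COCCl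
Why: Williamson-type O-alkylation that caps the two phenols as base- and organolithium-stable acetals under a hindered amine too weak to open the flavanone ring.

Step 4
Reactants: 7 (±)-7,4'-bis-O-MOM-liquiritigenin
Product: 8 (2S)-7,4'-bis-O-MOM-liquiritigenin
Conditions: Cp*RhCl[(R,R)-TsDPEN] (0.5 mol %), HCO2H/Et3N (5:2), EtOAc, rt, stopped at about 55 % conversion
Reagents that add atoms: none
Why: Kinetic resolution by Noyori–Ikariya asymmetric transfer hydrogenation, in which the (R,R)-catalyst reduces the (2R)-ketone to the cis-(2R,4R)-flavan-4-ol far faster than its antipode, so the recovered ketone is (2S) (at most 50 % yield, at least 98 % ee) with the 2-aryl group α, which is C2 of the target (the descriptor becomes R once C3 carries oxygen).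

Step 5
Reactants: 8 (2S)-7,4'-bis-O-MOM-liquiritigenin
Product: 9 (2S)-7-(methoxymethoxy)-2-[4-(methoxymethoxy)phenyl]-2H-chromen-4-yl triflate
Conditions: KN(SiMe3)2, THF, −78 °C; Comins' reagent, −78 °C
Reagents that add atoms: N-(5-chloropyridin-2-yl)bis(trifluoromethanesulfonimide), O=S(=O)(N(c1ccc(Cl)cn1)S(=O)(=O)C(F)(F)F)C(F)(F)F
Why: Kinetic enolate triflation in which deprotonation at C3 by a hindered amide at −78 °C and immediate O-sulfonylation outrun retro-oxa-Michael ring opening, so C2 keeps its configuration.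

Step 6
Reactants: 9 (2S)-chromen-4-yl triflate
Product: 10 (2S)-chromen-4-ylboronic acid pinacol ester
Conditions: B2pin2, PdCl2(PPh3)2 (3 mol %), PPh3, KOPh, toluene, 50 °C
Reagents that add atoms: bis(pinacolato)diboron, CC1(C)OB(OC1(C)C)B1OC(C)(C)C(C)(C)O1
Why: Miyaura borylation of an alkenyl triflate, in which oxidative addition, phenoxide-assisted transmetalation and reductive elimination replace OTf by Bpin without touching the allylic C2–O bond or the MOM ethers.

Step 7
Reactants: 4 resorcinol
Product: 11 1,3-bis(methoxymethoxy)benzene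
Conditions: MOMCl (2.4 equiv), i-Pr2NEt, CH2Cl2/DMF, 0 °C to rt
Reagents that add atoms: chloromethyl methyl ether, COCCl
Why: Williamson-type O-alkylation of both phenols, giving a 1,3-disubstituted arene suited to sterically controlled C–H borylation.

Step 8
Reactants: 11 1,3-bis(methoxymethoxy)benzene; 12 vinyl bromide
Product: 14 3,5-bis(methoxymethoxy)styrene, via arylboronate 13 (not isolated)
Conditions: [Ir(OMe)(cod)]2 (1 mol %), dtbpy (2 mol %), B2pin2 (0.55 equiv), THF, 80 °C; then 12, PdCl2(dppf) (3 mol %), aq K3PO4, 60 °C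
Reagents that add atoms: bis(pinacolato)diboron, CC1(C)OB(OC1(C)C)B1OC(C)(C)C(C)(C)O1 (boron group of 13 only)
Why: Sterically controlled iridium-catalysed C–H borylation reaches only C5 (the one C–H not ortho to an OMOM group), and the crude boronate undergoes Suzuki–Miyaura coupling with vinyl bromide in the same flask.

Step 9
Reactants: 15 catechol
Product: 16 1,2-bis(methoxymethoxy)benzene
Conditions: MOMCl (2.4 equiv), i-Pr2NEt, CH2Cl2/DMF, 0 °C to rt
Reagents that add atoms: chloromethyl methyl ether, COCCl
Why: Williamson-type O-alkylation that masks the oxidation-prone catechol before halogenation and palladium chemistry.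

Step 10
Reactants: 16 1,2-bis(methoxymethoxy)benzene
Product: 17 4-bromo-1,2-bis(methoxymethoxy)benzene
Conditions: NBS, MeCN, 0 °C
Reagents that add atoms: N-bromosuccinimide, O=C1CCC(=O)N1Br
Why: Electrophilic aromatic bromination that goes para to one alkoxy group and away from the hindered ortho sites, as with veratrole.

Step 11
Reactants: 14 3,5-bis(methoxymethoxy)styrene; 17 4-bromo-1,2-bis(methoxymethoxy)benzene
Product: 18 (E)-3,5,3',4'-tetrakis(methoxymethoxy)stilbene
Conditions: Pd2(dba)3 (1 mol %), P(t-Bu)3·HBF4 (4 mol %), Cy2NMe, dioxane, 80 °C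
Reagents that add atoms: none
Why: Mizoroki–Heck reaction in which the bulky electron-rich phosphine allows oxidative addition of the electron-rich aryl bromide and terminal arylation of the styrene gives the E-stilbene.

Step 12
Reactants: 18 (E)-3,5,3',4'-tetrakis(methoxymethoxy)stilbene
Product: 19 (E)-2-bromo-3,5,3',4'-tetrakis(methoxymethoxy)stilbene
Conditions: NBS (1.0 equiv), CH2Cl2, −78 to 0 °C
Reagents that add atoms: N-bromosuccinimide, O=C1CCC(=O)N1Br
Why: Electrophilic aromatic bromination at C2 of ring D, which is ortho to one OMOM and para to the other, more activated than any ring E position and less hindered than C4 between the two OMOM groups, ring substitution outrunning addition to the alkene at low temperature as known for resveratrol ethers.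

Step 13
Reactants: 19 (E)-2-bromo-3,5,3',4'-tetrakis(methoxymethoxy)stilbene; 10 (2S)-chromen-4-ylboronic acid pinacol ester
Product: 24 (2R,3S,4S)-3-O-TBS-hexa-O-MOM ether of the target, via aryllithium 20 (not isolated), via alkenyl ate complex 21 (not isolated), via oxiranyl ate complex 22 (not isolated), via tertiary boronic ester 23 (not isolated)
Conditions: 19, n-BuLi, THF, −78 °C; 10, −78 °C; DMDO (1.05 equiv, CH2Cl2), −78 °C; TBSOTf, −78 to −20 °C; solvent swap to toluene, TBAF·3H2O (1.5 equiv), rt
Reagents that add atoms: n-butyllithium, [Li]CCCC (lithium of 20 to 22); dimethyldioxirane, CC1(C)OO1 (O at C3); tert-butyldimethylsilyl triflate, CC(C)(C)[Si](C)(C)OS(=O)(=O)C(F)(F)F (TBS group)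
Why: Proposed new method: an oxygen electrophile triggers the 1,2-metallate rearrangement of an alkenyl boronate complex; in ate complex 21 the C3=C4 bond is an enamine-like π-nucleophile, so DMDO transfers oxygen to it at −78 °C (the stilbene alkene is inert at this temperature, and tetracoordinate boron has no vacant orbital for direct B-oxidation) from the face anti to the C2 aryl group, giving oxiranyl ate 22 and setting C3; TBSOTf then pulls the benzylic C4–O bond and the ring D aryl group migrates from boron to C4 antiperiplanar to the leaving oxygen (inversion at C4, so the aryl group ends trans to O-3 and cis to the 2-aryl group), the oxygen being capped as OTBS so that the cis β-oxido boronate cannot collapse by boron-Wittig-type syn elimination; fluoride-assisted protodeboronation of the dibenzylic tertiary boronic ester 23 proceeds with retention and places H on the β face (4S); closest known reaction types are the Zweifel olefination and related halogen-, selenium- or carbon-electrophile-induced 1,2-shifts of vinyl boronate complexes, the homologation of boronic esters with lithiated epoxides (same oxiranyl ate intermediate, silyl triflate promoted) and the TBAF·3H2O protodeboronation of tertiary diarylalkyl boronic esters.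

Step 14
Reactants: 24 (2R,3S,4S)-3-O-TBS-hexa-O-MOM ether of the target
Product: 25 target, (2R,3S,4S)-4-{2,4-dihydroxy-6-[(E)-3,4-dihydroxystyryl]phenyl}-2-(4-hydroxyphenyl)chromane-3,7-diol
Conditions: HCl (1.25 M in MeOH), THF, 40 °C, Ar
Reagents that add atoms: none
Why: Acid-catalysed transacetalisation and silyl ether methanolysis remove all seven protecting groups at once, and the resorcinol-type ring A (no 5-OH) keeps the C4–aryl and C2–O bonds inert to dilute acid, so no stereocentre is touched.

**Compound list**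
1 | 4-iodophenol | Oc1ccc(I)cc1 | starting material
2 | acrylic acid | C=CC(=O)O | starting material
3 | (E)-4-hydroxycinnamic acid | O=C(O)/C=C/c1ccc(O)cc1 | intermediate
4 | resorcinol | Oc1cccc(O)c1 | starting material
5 | isoliquiritigenin, (E)-2',4',4-trihydroxychalcone | O=C(/C=C/c1ccc(O)cc1)c1ccc(O)cc1O | intermediate
6 | (±)-liquiritigenin, racemic 7,4'-dihydroxyflavanone | O=C1CC(c2ccc(O)cc2)Oc2cc(O)ccc21 | intermediate
7 | (±)-7-(methoxymethoxy)-2-[4-(methoxymethoxy)phenyl]chroman-4-one | O=C1CC(c2ccc(OCOC)cc2)Oc2cc(OCOC)ccc21 | intermediate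
8 | (2S)-7-(methoxymethoxy)-2-[4-(methoxymethoxy)phenyl]chroman-4-one | O=C1C[C@@H](c2ccc(OCOC)cc2)Oc2cc(OCOC)ccc21 | intermediate
9 | (2S)-7-(methoxymethoxy)-2-[4-(methoxymethoxy)phenyl]-2H-chromen-4-yl trifluoromethanesulfonate | O=S(=O)(OC1=C[C@@H](c2ccc(OCOC)cc2)Oc2cc(OCOC)ccc21)C(F)(F)F | intermediate
10 | 2-{(2S)-7-(methoxymethoxy)-2-[4-(methoxymethoxy)phenyl]-2H-chromen-4-yl}-4,4,5,5-tetramethyl-1,3,2-dioxaborolane | CC1(C)OB(OC1(C)C)C1=C[C@@H](c2ccc(OCOC)cc2)Oc2cc(OCOC)ccc21 | intermediate
11 | 1,3-bis(methoxymethoxy)benzene | COCOc1cccc(OCOC)c1 | intermediate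
12 | vinyl bromide | C=CBr | starting material
13 | 2-[3,5-bis(methoxymethoxy)phenyl]-4,4,5,5-tetramethyl-1,3,2-dioxaborolane | COCOc1cc(OCOC)cc(B2OC(C)(C)C(C)(C)O2)c1 | intermediate
14 | 3,5-bis(methoxymethoxy)styrene | C=Cc1cc(OCOC)cc(OCOC)c1 | intermediate
15 | catechol | Oc1ccccc1O | starting material
16 | 1,2-bis(methoxymethoxy)benzene | COCOc1ccccc1OCOC | intermediate
17 | 4-bromo-1,2-bis(methoxymethoxy)benzene | COCOc1ccc(Br)cc1OCOC | intermediate
18 | (E)-3,5,3',4'-tetrakis(methoxymethoxy)stilbene | COCOc1cc(OCOC)cc(/C=C/c2ccc(OCOC)c(OCOC)c2)c1 | intermediate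
19 | (E)-2-bromo-3,5,3',4'-tetrakis(methoxymethoxy)stilbene | COCOc1cc(OCOC)c(Br)c(/C=C/c2ccc(OCOC)c(OCOC)c2)c1 | intermediate
20 | (E)-2-lithio-3,5,3',4'-tetrakis(methoxymethoxy)stilbene | COCOc1cc(OCOC)c([Li])c(/C=C/c2ccc(OCOC)c(OCOC)c2)c1 | intermediate
21 | lithium (pinacolato)borate carrying the (2S)-chromen-4-yl group of 10 and the stilben-2-yl group of 20 | [Li+].COCOc1ccc([C@H]2Oc3cc(OCOC)ccc3C(=C2)[B-]2(OC(C)(C)C(C)(C)O2)c2c(OCOC)cc(OCOC)cc2/C=C/c2ccc(OCOC)c(OCOC)c2)cc1 | intermediate
22 | (2R,3R,4S)-3,4-epoxide of 21, oxirane on the face anti to the 2-aryl group, boron on C4 | [Li+].COCOc1ccc([C@H]2Oc3cc(OCOC)ccc3[C@]4([B-]5(OC(C)(C)C(C)(C)O5)c5c(OCOC)cc(OCOC)cc5/C=C/c5ccc(OCOC)c(OCOC)c5)O[C@H]24)cc1 | intermediate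
23 | (2R,3S,4S)-4-Bpin-4-(stilben-2-yl)-3-OTBS flavan, aryl α and Bpin β at C4 | COCOc1ccc([C@H]2Oc3cc(OCOC)ccc3[C@@](B4OC(C)(C)C(C)(C)O4)(c4c(OCOC)cc(OCOC)cc4/C=C/c4ccc(OCOC)c(OCOC)c4)[C@@H]2O[Si](C)(C)C(C)(C)C)cc1 | intermediate
24 | (2R,3S,4S)-3-O-TBS-hexa-O-MOM ether of the target | COCOc1ccc([C@H]2Oc3cc(OCOC)ccc3[C@@H](c3c(OCOC)cc(OCOC)cc3/C=C/c3ccc(OCOC)c(OCOC)c3)[C@@H]2O[Si](C)(C)C(C)(C)C)cc1 | intermediate
25 | (2R,3S,4S)-4-{2,4-dihydroxy-6-[(E)-3,4-dihydroxystyryl]phenyl}-2-(4-hydroxyphenyl)chromane-3,7-diol | Oc1ccc([C@H]2Oc3cc(O)ccc3[C@@H](c3c(O)cc(O)cc3/C=C/c3ccc(O)c(O)c3)[C@@H]2O)cc1 | target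

**Totals**
Total step count: 14. Longest linear sequence: 8 steps (1, 2, 3, 4, 5, 6, 13, 14).

**Three steps most likely to fail**

Step 13 (proposed new step). The risks are oxygen transfer to a boron-bound carbon instead of C3, loss of B and O to give the 4-arylflav-3-ene, and slow ate formation with the doubly ortho-substituted aryllithium.

The fallback uses known chemistry. It sets out from 8 and 18 and comes back at 25.
- The potassium enolate of 8 is hydroxylated with 2-(phenylsulfonyl)-3-phenyloxaziridine, anti to the 2-aryl group, to give (2R,3R)-3-hydroxy-7,4'-bis-O-MOM-flavanone F1.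
- HCl in MeOH frees (2R,3R)-garbanzol F2.
- NaBH4 reduces it to (2R,3S,4R)-flavan-3,4,7,4'-tetraol F3.
- Separately, 18 is deprotected with HCl in MeOH to piceatannol F4.
- F3 and an excess of F4 are condensed in 0.1 M aqueous HCl at room temperature. The C4 benzylic cation is attacked by C2 of the stilbene resorcinol ring, mainly trans to the 3-OH.
- This gives 25 after separation from the 4β epimer.

Step 5. The risk is retro-oxa-Michael opening of the enolate to the chalcone phenoxide, with loss of material and of ee.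

The fallback avoids any C3 carbanion. It sets out from 8 and comes back at 10.
- Hydrazine hydrate in EtOH converts 8 into the (2S)-flavanone hydrazone F5.
- Barton iodination (I2, tetramethylguanidine, THF, 0 °C) gives (2S)-4-iodo-7-(methoxymethoxy)-2-[4-(methoxymethoxy)phenyl]-2H-chromene F6.
- Miyaura borylation (B2pin2, PdCl2(dppf), KOAc, dioxane, 80 °C) delivers 10.

Step 2. The risks are hydroarylation and lactonisation to the 4-aryl-dihydrocoumarin, or decarboxylation of 3 under BF3.

The fallback builds the chalcone by aldol chemistry. It sets out from 4 and 1 and comes back at 5, and step 1 is then not needed.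
- Nencki acylation of 4 with acetic acid and ZnCl2 gives 2,4-dihydroxyacetophenone F7.
- Compound 1 is treated with i-PrMgCl·LiCl (2.2 equiv) and then DMF to give 4-hydroxybenzaldehyde F8.
- Claisen–Schmidt condensation of F7 and F8 (KOH, EtOH/H2O) gives 5, which re-enters at the NaOAc cyclisation of step 2.

**Further compounds**
F1 | step 13 | (2R,3R)-3-hydroxy-7-(methoxymethoxy)-2-[4-(methoxymethoxy)phenyl]chroman-4-one | COCOc1ccc([C@H]2Oc3cc(OCOC)ccc3C(=O)[C@@H]2O)cc1
F2 | step 13 | (2R,3R)-3,7-dihydroxy-2-(4-hydroxyphenyl)chroman-4-one (garbanzol) | Oc1ccc([C@H]2Oc3cc(O)ccc3C(=O)[C@@H]2O)cc1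
F3 | step 13 | (2R,3S,4R)-2-(4-hydroxyphenyl)chromane-3,4,7-triol | Oc1ccc([C@H]2Oc3cc(O)ccc3[C@@H](O)[C@@H]2O)cc1
F4 | step 13 | piceatannol, (E)-3,5,3',4'-tetrahydroxystilbene | Oc1cc(O)cc(/C=C/c2ccc(O)c(O)c2)c1
F5 | step 5 | hydrazone of (2S)-7-(methoxymethoxy)-2-[4-(methoxymethoxy)phenyl]chroman-4-one | NN=C1C[C@@H](c2ccc(OCOC)cc2)Oc2cc(OCOC)ccc21
F6 | step 5 | (2S)-4-iodo-7-(methoxymethoxy)-2-[4-(methoxymethoxy)phenyl]-2H-chromene | IC1=C[C@@H](c2ccc(OCOC)cc2)Oc2cc(OCOC)ccc21
F7 | step 2 | 2,4-dihydroxyacetophenone | CC(=O)c1ccc(O)cc1O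
F8 | step 2 | 4-hydroxybenzaldehyde | O=Cc1ccc(O)cc1
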